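All constants are made up.

Of the substrate charged, I want the amount standing as intermediate in each set-up when it is read, and the charge gives me the first ceiling on that amount.

| setting | Wednesday's | Sunday's | Saturday's |
|---|---|---|---|
| substrate | 0.10 M | 0.10 M | 0.10 M |
| time | 2.5 h |  |  |
| remark | everything together in a closed stirred flask, run for 2.5 h | a single well-mixed tank run continuously and read at steady state, 25.0 h in it on average | one stirred flow tank at steady state, fed with the mixture as stated, mean residence time 2.5 h |

    substrate → intermediate (k1 = 0.00546 s⁻¹)
    intermediate ⇌ isomer of the product (K2 = 20, k2 = 1.67 × 10⁻⁴ s⁻¹)
    substrate + intermediate → side product (k3 = 0.00387 M⁻¹ s⁻¹)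
    intermediate ⇌ target (K4 = 0.72, k4 = 4.95 × 10⁻⁴ s⁻¹)

- a species is counted by the substrate in it: one side product counts as two
- the stated concentrations are those of everything mixed, before any reaction; amounts are the same in each set-up
- run time (Wednesday's): 2.5 h

* order of the set-ups by the amount of intermediate at the outlet or at the end, in percent of the substrate put in, highest first (Wednesday's / Sunday's / Saturday's)
* amount of intermediate at the outlet or at the end, in percent of the substrate put in, Wednesday's
* amount of intermediate at the outlet or at the end, in percent of the substrate put in, Sunday's
* amount of intermediate at the outlet or at the end, in percent of the substrate put in, Saturday's

I call intermediate, isomer of the product and target together the pool. In a tank at steady state, one mean level replaces the curve of a closed flask. The balance of the isomer gives its concentration as c(intermediate) times a ratio: forward rate constant times mean residence time τ, divided by one plus that product over the equilibrium constant. Target follows the same form with its own constants. The step to side product enters neither balance, so it shrinks the pool without moving the split. One over one plus the two ratios is therefore the tank share, for Saturday's 33.1 %, the fraction of the pool standing as intermediate.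

The pool cannot exceed the charge, so that share is my ceiling for Saturday's. For a floor, I subtract the substrate still in the tank and the side product, counted as two. I take substrate as step one alone leaves it and intermediate at its ceiling, which gives 31.0 %. Feeding that floor back, with step three added to the substrate balance, lowers the ceiling to 31.1 %. Sunday's tank share, 9.72 %, is its ceiling.

Wednesday's closed flask has a curve, so I give it an estimate and no bound. The forward half-life of 0.39 h for the step to target is short against the 2.5 h run, so I hold target in balance with intermediate (a pre-equilibrium) and let the pair drain to the isomer. With the pool taken as the charge, that gives 24.3 %. My order is Saturday's > Wednesday's > Sunday's.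

The forecast gives 22.5 % for Wednesday's, 9.57 % for Sunday's and 31.1 % for Saturday's, in the order Saturday's > Wednesday's > Sunday's, and for Wednesday's it says the "pool then relaxes linearly". Its Saturday's figure stands above my floor. My ceiling of 33.1 % stands above that figure. My Wednesday's estimate is higher than its figure.

The simulation gives 22.6 % for Wednesday's, 9.57 % for Sunday's and 31.1 % for Saturday's, in the order Saturday's > Wednesday's > Sunday's. Dividing Saturday's reading by its tank share 33.1 % puts the pool at 94.0 % of the charge. The same division on Sunday's, with tank share 9.72 %, gives 98.5 %. With the loss to side product struck out, Sunday's tank reads 9.70 %, level with that share.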